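## Structural features

Xanthogalenol is a chalcone. Ring A, a phloroglucinol-type benzene, and ring B, a 4-hydroxyphenyl group, are joined by a three-carbon enone C(=O)–C(α)=C(β), with the carbonyl on C1' of ring A and C(β) on C1 of ring B. Ring A carries hydroxyls at C2' and C6' on both sides of the carbonyl, a prenyl (3-methylbut-2-en-1-yl) chain at C3', a methoxy group at C4' para to the carbonyl, and its only hydrogen at C5'. The molecule has no stereocentre, so none stand next to each other; the single stereochemical element is the E geometry of the C(α)=C(β) double bond. Two groupings are fragile. The 2',6'-dihydroxy enone closes to flavanones by oxa-Michael addition in base or strong acid. The prenyl olefin beside C2'-OH cyclises to a 2,2-dimethylchroman in acid and tolerates neither hydrogenation nor electrophilic oxidants. The real difficulty is the regiochemistry of ring A: one of three oxygens must be methylated para to the carbonyl, exactly one prenyl group must sit between OMe and OH, and both ortho hydroxyls must end up free without flavanone closure. The key step uses the fact that the C1' carbonyl is flanked by C2'-OH and C6'-OH. Ring A can therefore enter as the salicylaldehyde-type aldehyde 11, whose phenoxide guides rhodium into the formyl C–H bond, and the E-enone is the result of syn addition of that hydrogen and the acyl group across the triple bond of the para-oxygenated phenylacetylene 16. Before prenylation the ring A aldehyde has a mirror plane through C1' and C4', so C3' and C5' are equivalent and the prenyl position cannot be mis-assigned.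

## Logic of the disconnections

18 to 17. Only the aryl O–Si bond on ring B is cut. A silyl ether is chosen over an ester for two reasons. An aryl ester is an acyl donor toward the ring A phenoxides present in the coupling, and its basic methanolysis would expose the 2',6'-dihydroxy enone to the conditions under which it closes to flavanones. The forward step must therefore be near neutral, which buffered fluoride allows.

17 to 11 and 16. The C(=O)–C(α) bond is cut and the hydrogen on C(β) is returned to the formyl carbon, a retro-hydroacylation. This splits the molecule into two fragments of similar size with no change of oxidation level and no by-product, and it leaves both ring A hydroxyls free. The forward step must add H and acyl syn across the alkyne, place the acyl group on the terminal carbon, and leave the prenyl olefin untouched.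

16 to 15, then to 13 and 14, then to 12. The C(sp)–Si bond, the aryl–alkynyl C–C bond and the O–Si bond are cut in turn. This leads back to two commercial compounds, and the demand is only that the alkynyl silane can be removed while the hindered aryl silyl ether stays.

11 to 10. The two O–CH2 acetal bonds are cut. The acetals were needed as directing groups and as protection against organolithium reagents. The forward step must remove them under acid mild enough to spare the prenyl olefin next to the liberated C2 hydroxyl.

10 to 5 and 6. The C3–CH2 bond of the prenyl group is cut. Direct C-prenylation of 1 would have to choose among three nucleophilic ring carbons, whereas in 5 the two open positions are identical, so the regiochemistry is fixed by symmetry. The forward step must mask the aldehyde toward butyllithium, metalate the ring between OMe and the acetal oxygen, and alkylate at the primary carbon of 6.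

5 to 2, then to 1. The C1–CHO bond is cut, followed by the two acetal O–CH2 bonds. The carbon between the two acetal oxygens of 2 is the preferred lithiation site, which places the formyl group para to the methoxy group. The forward step needs selective metalation of that position over the two positions next to OMe.

## Other disconnections considered

Alternative 1: The cut is the C3'–CH2 bond at the chalcone stage. The forward step heats the 6'-O-prenyl ether A2 with Eu(fod)3, so that the prenyl group moves by Claisen shift to C5' and by Cope shift to C3', giving xanthogalenol 2',4-bis(methoxymethyl) ether A1 with C6'-OH freed on tautomerisation.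
- In its favour: the prenyl group is delivered intramolecularly to a defined carbon, O-prenylation is easy, and the enone of A2 comes from an aldol condensation whose regiochemistry is never in doubt. On that last point it is better than the chosen plan, where linear against branched insertion is open.
- Against it: the first dienone has a hydrogen at C5' and can enolise there, stopping at the reverse-prenyl stage. The Lewis acid and heat act on a chalcone that gains a free ortho hydroxyl during the reaction. A2 requires all three ring A oxygens to be told apart as methyl, methoxymethyl and prenyl before the condensation. Two acetals must finally be removed by acid from a 2',6'-dihydroxy chalcone with a prenyl group beside a hydroxyl.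
- Comparison: structurally the chosen plan fixes the ring A pattern early on a small, robust arene and ends with a buffered fluoride step. Mechanistically Alternative 1 relies on two consecutive sigmatropic shifts with a competing exit, while the chosen plan relies on one metal-mediated insertion with a regiochemical question. In step count the two are about equal.

Alternative 2: The cut is the C(β)–C1 bond to ring B. The forward step is a Heck arylation of the ring A vinyl ketone A4 with 1-iodo-4-(methoxymethoxy)benzene A5 under Pd(OAc)2 and a mild base, giving xanthogalenol tris(methoxymethyl) ether A3.
- In its favour: β-arylation of an enone by an aryl iodide is reliable, E geometry follows from syn β-hydride elimination, and no directing group is needed. On certainty of the bond-forming step it is better than the chosen plan.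
- Against it: A4 is a polymerisation-prone Michael acceptor flanked by two ortho ethers. It would be reached from 10 by vinyl addition and oxidation, two more steps than the single deprotection that gives 11. All three phenols must be protected, and the end is a triple acid deprotection on the sensitive chalcone.
- Comparison: both plans use the same ring A aldehyde 10, so on arene construction they are equal. Alternative 2 is one step longer after 10 and less atom-economic, and it moves the risk from the coupling to the last step.

Alternative 3: The cut is the C1'–C2' bond inside ring A. The forward step treats the pyranone A7 with Mg(OMe)2 in methanol. The lactone opens to a methyl ester, the magnesium-chelated diketone carbon attacks that ester, and the new six-membered carbocycle aromatises to xanthogalenol 4-O-methoxymethyl ether A6.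
- In its favour: the positions of OMe and prenyl are fixed by C4 and C3 of the pyranone, so no arene regiochemistry arises, and ring A appears with both hydroxyls free and unprotected. On these two points it is equal to or better than the chosen plan.
- Against it: the difficulty moves to A7, which needs C3-selective prenylation of a 4-methoxypyranone and acylation of its C6 side chain with a cinnamoyl unit. The enone is exposed to methoxide, which can add in conjugate fashion. The open-chain intermediate can also close by aldol rather than Claisen condensation. A6 is a 2',6'-dihydroxy chalcone formed in basic alcohol, and an acid deprotection still follows.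
- Comparison: mechanistically it asks one pot to form a ring in the presence of the most fragile function, where the chosen plan forms only one bond under nearly neutral conditions. It is also the longest of the four routes.

Key step: step 8

Assumption: the ring B hydroxyl is carried through the key step as a triisopropylsilyl ether. This is a change of protecting group only; the bond formed and the two coupling skeletons are unchanged.

## Route

Step 1
Reactants: 1 5-methoxyresorcinol (5-methoxybenzene-1,3-diol)
Product: 2 1-methoxy-3,5-bis(methoxymethoxy)benzene
Conditions: NaH (2.4 equiv), MOMCl (2.3 equiv), DMF, 0 °C to rt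
Reagents that add atoms: chloromethyl methyl ether, COCCl
Why: Williamson-type O-alkylation of both sodium phenoxides by the reactive α-chloro ether; the two acetal ethers are strong ortho-directing groups for the lithiations that follow and are removable later by mild acid.

Step 2
Reactants: 2 1-methoxy-3,5-bis(methoxymethoxy)benzene
Product: 5 4-methoxy-2,6-bis(methoxymethoxy)benzaldehyde, via aryllithium 3 (not isolated), via lithium hemiaminal alkoxide 4 (not isolated)
Conditions: n-BuLi (1.1 equiv), TMEDA, THF, 0 °C; DMF, 0 °C to rt; H2O
Reagents that add atoms: N,N-dimethylformamide, CN(C)C=O
Why: Directed ortho-metalation; the C–H between the two methoxymethoxy groups is the most acidic and is coordinated from both sides, so lithiation and formylation with DMF place the formyl group para to the methoxy group. The product has a mirror plane that makes C3 and C5 equivalent.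

Step 3
Reactants: 5 4-methoxy-2,6-bis(methoxymethoxy)benzaldehyde; 6 prenyl bromide (1-bromo-3-methylbut-2-ene)
Product: 10 4-methoxy-2,6-bis(methoxymethoxy)-3-(3-methylbut-2-en-1-yl)benzaldehyde, via lithium amino alkoxide 7 (not isolated), via ring-lithiated amino alkoxide 8 (not isolated), via prenylated amino alkoxide 9 (not isolated)
Conditions: lithium 4-methylpiperazin-1-ide (from 1-methylpiperazine, n-BuLi), THF, −20 °C; n-BuLi (1.3 equiv), −20 to 0 °C; CuBr·SMe2 (10 mol%), 6 (1.5 equiv), −78 to 0 °C; H2O
Reagents that add atoms: none
Why: In situ protection of the aldehyde as a lithium α-amino alkoxide, directed ortho-metalation at the only remaining kind of ring position (between OMe and OCH2OMe, C3 and C5 being identical), and copper-catalysed allylic substitution at the primary carbon of the prenyl bromide; aqueous work-up collapses the hemiaminal back to the aldehyde.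

Step 4
Reactants: 10 4-methoxy-2,6-bis(methoxymethoxy)-3-(3-methylbut-2-en-1-yl)benzaldehyde
Product: 11 2,6-dihydroxy-4-methoxy-3-(3-methylbut-2-en-1-yl)benzaldehyde
Conditions: 3 M HCl, MeOH, rt
Reagents that add atoms: none
Why: Acid-catalysed acetal exchange with methanol removes both methoxymethyl groups, which are activated by the ortho carbonyl; dilute acid at room temperature should stay below the point at which the prenyl olefin closes onto the neighbouring phenol.

Step 5
Reactants: 12 4-iodophenol
Product: 13 (4-iodophenoxy)triisopropylsilane
Conditions: TIPSCl (1.1 equiv), imidazole (1.1 equiv), DMF, rt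
Reagents that add atoms: chlorotriisopropylsilane, CC(C)[Si](Cl)(C(C)C)C(C)C
Why: Imidazole-promoted O-silylation of a phenol; the bulky silyl ether is inert to amines, carbonate and methanol in the next steps and to the hydroacylation conditions.

Step 6
Reactants: 13 (4-iodophenoxy)triisopropylsilane; 14 trimethylsilylacetylene (ethynyltrimethylsilane)
Product: 15 trimethyl{[4-(triisopropylsilyloxy)phenyl]ethynyl}silane
Conditions: PdCl2(PPh3)2 (2 mol%), CuI (4 mol%), Et3N, THF, rt
Reagents that add atoms: none
Why: Sonogashira coupling of an aryl iodide with a terminal alkyne; the silyl cap on the alkyne prevents double coupling and alkyne homocoupling of the product.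

Step 7
Reactants: 15 trimethyl{[4-(triisopropylsilyloxy)phenyl]ethynyl}silane
Product: 16 (4-ethynylphenoxy)triisopropylsilane
Conditions: K2CO3 (0.2 equiv), MeOH–THF, rt
Reagents that add atoms: none
Why: Base-catalysed methanolysis of the C(sp)–Si bond; the alkynyl trimethylsilyl group is cleaved much faster than the hindered aryl triisopropylsilyl ether, so the terminal alkyne is released selectively.

Step 8
Reactants: 11 2,6-dihydroxy-4-methoxy-3-(3-methylbut-2-en-1-yl)benzaldehyde; 16 (4-ethynylphenoxy)triisopropylsilane
Product: 17 xanthogalenol 4-O-triisopropylsilyl ether, (E)-1-[2,6-dihydroxy-4-methoxy-3-(3-methylbut-2-en-1-yl)phenyl]-3-[4-(triisopropylsilyloxy)phenyl]prop-2-en-1-one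
Conditions: [RhCl(cod)]2 (2.5 mol%), dppf (1,1'-bis(diphenylphosphino)ferrocene, Fe(C5H4PPh2)2, 5 mol%), Na2CO3 (10 mol%), toluene, 100 °C, slow addition of 16 (1.3 equiv)
Reagents that add atoms: none
Why: Carbonate deprotonates one ring A hydroxyl of 11, the phenoxide binds monovalent rhodium, and oxidative addition of the neighbouring formyl C–H gives a five-membered O,C-chelated acyl hydride of trivalent rhodium in which the chelate holds the acyl group and suppresses decarbonylation. The alkyne 16 then coordinates and inserts into the Rh–H bond in syn fashion, hydride going to the aryl-bearing carbon and rhodium to the terminal carbon, and acyl–vinyl reductive elimination forms the C(=O)–C(α) bond and returns monovalent rhodium. The closest known reaction type is the rhodium-catalysed intermolecular hydroacylation of alkynes with salicylaldehydes to 2-hydroxyaryl vinyl ketones. No ring is closed and no stereocentre is formed; the E geometry follows directly from syn delivery of H and acyl to the triple bond. The step needs linear over branched regiochemistry, which is favoured because the acyl group flanked by two ortho oxygens and the wide-bite-angle diphosphine both penalise rhodium at the internal carbon, although this is not guaranteed for an arylalkyne. It also needs chemoselectivity for the alkyne over the prenyl olefin, which is trisubstituted and too hindered to insert. Either flanking hydroxyl can anchor the metal and both remain free in 17, so it does not matter which one directs. Sub-stoichiometric carbonate in an apolar solvent and slow addition of the alkyne are meant to hold back oxa-Michael closure of the product and alkyne oligomerisation, and the silyl ether cannot transfer to the ring A phenoxides as an ester could.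

Step 9
Reactants: 17 xanthogalenol 4-O-triisopropylsilyl ether
Product: 18 xanthogalenol, (E)-1-[2,6-dihydroxy-4-methoxy-3-(3-methylbut-2-en-1-yl)phenyl]-3-(4-hydroxyphenyl)prop-2-en-1-one
Conditions: TBAF (1.1 equiv), AcOH (1.1 equiv), THF, 0 °C
Reagents that add atoms: none
Why: Fluoride-induced cleavage of an aryl silyl ether, which is fast because the para-acylvinyl phenoxide is a good leaving group; the acetic acid buffer protonates the phenoxide at once, so the 2',6'-dihydroxy enone never sits in a basic medium and the E double bond and prenyl group are untouched.

## Compound list

1 | 5-methoxyresorcinol (5-methoxybenzene-1,3-diol) | COc1cc(O)cc(O)c1 | starting material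
2 | 1-methoxy-3,5-bis(methoxymethoxy)benzene | COCOc1cc(OC)cc(OCOC)c1 | intermediate
3 | [4-methoxy-2,6-bis(methoxymethoxy)phenyl]lithium | [Li]c1c(OCOC)cc(OC)cc1OCOC | intermediate (not isolated)
4 | lithium (dimethylamino)[4-methoxy-2,6-bis(methoxymethoxy)phenyl]methanolate (racemic) | [Li]OC(N(C)C)c1c(OCOC)cc(OC)cc1OCOC | intermediate (not isolated)
5 | 4-methoxy-2,6-bis(methoxymethoxy)benzaldehyde | COCOc1cc(OC)cc(OCOC)c1C=O | intermediate
6 | prenyl bromide (1-bromo-3-methylbut-2-ene) | CC(C)=CCBr | starting material
7 | lithium [4-methoxy-2,6-bis(methoxymethoxy)phenyl](4-methylpiperazin-1-yl)methanolate (racemic) | [Li]OC(N1CCN(C)CC1)c1c(OCOC)cc(OC)cc1OCOC | intermediate (not isolated)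
8 | lithium [3-lithio-4-methoxy-2,6-bis(methoxymethoxy)phenyl](4-methylpiperazin-1-yl)methanolate (racemic) | [Li]OC(N1CCN(C)CC1)c1c(OCOC)cc(OC)c([Li])c1OCOC | intermediate (not isolated)
9 | lithium [4-methoxy-2,6-bis(methoxymethoxy)-3-(3-methylbut-2-en-1-yl)phenyl](4-methylpiperazin-1-yl)methanolate (racemic) | [Li]OC(N1CCN(C)CC1)c1c(OCOC)cc(OC)c(CC=C(C)C)c1OCOC | intermediate (not isolated)
10 | 4-methoxy-2,6-bis(methoxymethoxy)-3-(3-methylbut-2-en-1-yl)benzaldehyde | COc1cc(OCOC)c(C=O)c(OCOC)c1CC=C(C)C | intermediate
11 | 2,6-dihydroxy-4-methoxy-3-(3-methylbut-2-en-1-yl)benzaldehyde | COc1cc(O)c(C=O)c(O)c1CC=C(C)C | intermediate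
12 | 4-iodophenol | Oc1ccc(I)cc1 | starting material
13 | (4-iodophenoxy)triisopropylsilane | CC(C)[Si](Oc1ccc(I)cc1)(C(C)C)C(C)C | intermediate
14 | trimethylsilylacetylene (ethynyltrimethylsilane) | C#C[Si](C)(C)C | starting material
15 | trimethyl{[4-(triisopropylsilyloxy)phenyl]ethynyl}silane | CC(C)[Si](Oc1ccc(C#C[Si](C)(C)C)cc1)(C(C)C)C(C)C | intermediate
16 | (4-ethynylphenoxy)triisopropylsilane | CC(C)[Si](Oc1ccc(C#C)cc1)(C(C)C)C(C)C | intermediate
17 | xanthogalenol 4-O-triisopropylsilyl ether (E double bond) | COc1cc(O)c(C(=O)/C=C/c2ccc(O[Si](C(C)C)(C(C)C)C(C)C)cc2)c(O)c1CC=C(C)C | intermediate
18 | xanthogalenol (E double bond) | COc1cc(O)c(C(=O)/C=C/c2ccc(O)cc2)c(O)c1CC=C(C)C | target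

## Step count and least certain steps

Total step count: 9. Longest linear sequence: 6 steps (steps 1, 2, 3, 4, 8 and 9); the alkyne branch (steps 5 to 7) joins at step 8.

Step 8 (key step). Alkyne insertion may turn toward the branched 1,1-disubstituted enone, because arylalkynes can place the metal on the benzylic carbon. Further hazards are oligomerisation of the terminal alkyne on rhodium, slow C–H activation of a crowded and doubly hydrogen-bonded aldehyde, and closure of a ring A hydroxyl onto the new enone at 100 °C. The fallback builds the enone by aldol condensation and sets out from 10. MeMgBr in THF at 0 °C should give the methyl carbinol 1-[4-methoxy-2,6-bis(methoxymethoxy)-3-(3-methylbut-2-en-1-yl)phenyl]ethan-1-ol F1. Dess–Martin periodinane in CH2Cl2 should oxidise it to the methyl ketone 1-[4-methoxy-2,6-bis(methoxymethoxy)-3-(3-methylbut-2-en-1-yl)phenyl]ethan-1-one F2. Claisen–Schmidt condensation of F2 with commercial 4-(methoxymethoxy)benzaldehyde (KOH, EtOH–H2O, rt) should give xanthogalenol tris(methoxymethyl) ether F3. Finally 3 M HCl in MeOH at rt removes the three acetals, and the fallback comes back to the route at 18.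

Step 3. Ring lithiation may be incomplete beside the bulky masked aldehyde, butyllithium may add to the carbonyl if the amino alkoxide collapses, and the copper-mediated substitution may occur with allylic transposition to give the 1,1-dimethylallyl isomer. The fallback replaces metalation by halogenation and cross-coupling and sets out from 5. N-bromosuccinimide in MeCN at 0 °C should brominate one of the two equivalent open positions to give 3-bromo-4-methoxy-2,6-bis(methoxymethoxy)benzaldehyde F4. Stille coupling of F4 with tributyl(3-methylbut-2-en-1-yl)stannane (Pd(PPh3)4, CsF, DMF, 90 °C) should then deliver the linear prenyl group, and the fallback comes back to the route at 10.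

Step 4. Acid may trigger closure of the prenyl olefin onto the freed C2 hydroxyl or Markovnikov addition of methanol to the olefin before both acetals are gone. The fallback removes the acetals before any prenyl group is present and uses the symmetry of ring A; it sets out from 5 and also bypasses step 3. 3 M HCl in MeOH should give 2,6-dihydroxy-4-methoxybenzaldehyde F5. Mono-etherification with tert-butyl 2-methylbut-3-en-2-yl carbonate under Pd(PPh3)4 in THF at 0 °C (Tsuji–Trost O-allylation at the tertiary terminus) should give 2-hydroxy-4-methoxy-6-[(2-methylbut-3-en-2-yl)oxy]benzaldehyde F6. Heating F6 in toluene at 110 °C should bring about an aromatic Claisen rearrangement to the only free ortho carbon, which delivers the prenyl group in its linear form, and the fallback comes back to the route at 11.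

Step 9. Fluoride that is not fully buffered may deprotonate a ring A hydroxyl and start oxa-Michael closure onto the enone, and a long reaction time may allow E to Z isomerisation in light. The fallback avoids any deprotection on the chalcone and sets out from 16. TBAF in THF at 0 °C should give 4-ethynylphenol F7, which is used at once with 11 under the conditions of step 8. The simple phenol is less acidic than the ring A hydroxyls and cannot form the chelate, so it should be a spectator, and the fallback comes back to the route at 18.

## Further compounds

F1 | step 8 | 1-[4-methoxy-2,6-bis(methoxymethoxy)-3-(3-methylbut-2-en-1-yl)phenyl]ethan-1-ol (racemic) | COc1cc(OCOC)c(C(C)O)c(OCOC)c1CC=C(C)C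
F2 | step 8 | 1-[4-methoxy-2,6-bis(methoxymethoxy)-3-(3-methylbut-2-en-1-yl)phenyl]ethan-1-one | COc1cc(OCOC)c(C(C)=O)c(OCOC)c1CC=C(C)C
F3 | step 8 | xanthogalenol tris(methoxymethyl) ether (E double bond) | COc1cc(OCOC)c(C(=O)/C=C/c2ccc(OCOC)cc2)c(OCOC)c1CC=C(C)C
F4 | step 3 | 3-bromo-4-methoxy-2,6-bis(methoxymethoxy)benzaldehyde | COc1cc(OCOC)c(C=O)c(OCOC)c1Br
F5 | step 4 | 2,6-dihydroxy-4-methoxybenzaldehyde | COc1cc(O)c(C=O)c(O)c1
F6 | step 4 | 2-hydroxy-4-methoxy-6-[(2-methylbut-3-en-2-yl)oxy]benzaldehyde | COc1cc(O)c(C=O)c(OC(C)(C)C=C)c1
F7 | step 9 | 4-ethynylphenol | Oc1ccc(C#C)cc1
A1 | alternative 1 | xanthogalenol 2',4-bis(methoxymethyl) ether (E double bond) | COc1cc(O)c(C(=O)/C=C/c2ccc(OCOC)cc2)c(OCOC)c1CC=C(C)C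
A2 | alternative 1 | (E)-1-[4-methoxy-2-(methoxymethoxy)-6-(3-methylbut-2-en-1-yloxy)phenyl]-3-[4-(methoxymethoxy)phenyl]prop-2-en-1-one | COc1cc(OCC=C(C)C)c(C(=O)/C=C/c2ccc(OCOC)cc2)c(OCOC)c1
A3 | alternative 2 | xanthogalenol tris(methoxymethyl) ether (E double bond) | COc1cc(OCOC)c(C(=O)/C=C/c2ccc(OCOC)cc2)c(OCOC)c1CC=C(C)C
A4 | alternative 2 | 1-[4-methoxy-2,6-bis(methoxymethoxy)-3-(3-methylbut-2-en-1-yl)phenyl]prop-2-en-1-one | COc1cc(OCOC)c(C(=O)C=C)c(OCOC)c1CC=C(C)C
A5 | alternative 2 | 1-iodo-4-(methoxymethoxy)benzene | COCOc1ccc(I)cc1
A6 | alternative 3 | xanthogalenol 4-O-methoxymethyl ether (E double bond) | COc1cc(O)c(C(=O)/C=C/c2ccc(OCOC)cc2)c(O)c1CC=C(C)C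
A7 | alternative 3 | 4-methoxy-6-{(E)-4-[4-(methoxymethoxy)phenyl]-2-oxobut-3-en-1-yl}-3-(3-methylbut-2-en-1-yl)-2H-pyran-2-one | COc1cc(CC(=O)/C=C/c2ccc(OCOC)cc2)oc(=O)c1CC=C(C)C
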